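Slowness here is shared: the making of intermediate A (0.00972 s⁻¹) and the two arrows to product (0.0112 s⁻¹ and 0.00846 s⁻¹) have rate constants of like size, and the set-ups differ both in time and in vessel.

    substrate ⇌ intermediate A (K1 = 11, k1 = 0.00972 s⁻¹)
    intermediate A → product (k2 = 0.0112 s⁻¹)
    substrate ⇌ intermediate B (K3 = 0.98, k3 = 0.0862 s⁻¹)
    intermediate B → product (k4 = 0.00846 s⁻¹)
    substrate + product ⇌ idle adduct, settled at all times (K5 = 3.3 M⁻¹)

common to all: substrate 0.23 M

| run | time | remark |
|---|---|---|
| dawn | 2.0 min | plug flow through a tube for 2.0 min, no back-mixing |
| summer |  | one stirred flow tank at steady state, fed with the mixture as stated, mean residence time 20.0 min |
| noon | 2.0 min | everything together in a closed stirred flask, run for 2.0 min |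
| autumn |  | a single well-mixed tank run continuously and read at steady state, 2.0 min in it on average |

- the set-up with the highest amount of product at the outlet or at the end, in percent of the substrate put in ("none" if the first two lie within 2 percentage points) (dawn / summer / noon / autumn / none)
- amount of product at the outlet or at the end, in percent of the substrate put in, dawn
- amount of product at the outlet or at the end, in percent of the substrate put in, summer
- amount of product at the outlet or at the end, in percent of the substrate put in, noon
- amount of product at the outlet or at the end, in percent of the substrate put in, autumn

- percent here means substrate units held: one idle adduct counts as two
- what is said of product includes idle adduct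
- the stated concentrations are those of everything mixed, before any reaction; amounts are the same in each set-up
- in an amount of product, one idle adduct counts as one product
- run time (dawn): 2.0 min

The ladder runs from the fastest rung down. The idle adduct stands at balance at every moment, and its constant times the charged substrate is 0.76. Next, substrate and intermediate B relax together with a half-life of 3.98 s, much shorter than the 1.09 min for substrate and intermediate A, both ways together. On that same slow rung stand the arrows to product, with half-lives of 1.03 min from intermediate A and 1.37 min from intermediate B.

Both arrows draw on intermediates that are fed from free substrate, so in a tank at steady state the making of product is first order in c(substrate). In a tank, each intermediate stands at what is made over what leaves by falling back, going to product or washing out: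

c(intermediate A)/c(substrate): summer 0.752, autumn 0.476

c(intermediate B)/c(substrate): summer 0.886, autumn 0.823

The tank ratio, product leaving per free substrate leaving, is a Damköhler number: the mean residence time times the two ratios, each weighted by its arrow to product. No arrow to product starts from the idle adduct, so it does not appear in the ratio.

summer: 19.1; autumn: 1.48

Reckoned by hand without the idle adduct, the product share is the ratio over one plus the three ratios: 87.9 % in summer and 39.1 % in autumn.

Dawn and noon obey the same equations over the same 2.0 min, about twice the half-life from intermediate A. In that time the arrow from intermediate A, the faster of the two to product, turns 73.9 % of a portion standing as intermediate A into product, less than the summer share, so my pick is summer.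

The forecast says summer, with 46.5 % for dawn, 85.4 % for summer, 46.5 % for noon and 36.8 % for autumn; the short tank falls low since “it runs entirely at the low, depleted concentrations”. My tank shares stand above its figures.

The simulation gives 46.4 % for dawn, 85.4 % for summer, 46.4 % for noon and 36.8 % for autumn, so the best set-up is summer. Substrate in the summer tank stands at 0.0103 M everywhere, which is 4.47 % of the charge. Times the tank ratio of 19.1, that share gives 85.4 % of product in summer. In the autumn tank substrate stands at 0.0574 M, and its ratio of 1.48 gives 36.8 %.

The numbers are invented; the flask was simulated.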